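Slowness is the risk in a cold flask, and waste of reagent is the risk in a warm one, so before you charge a run of 2.0 min you have to decide which temperature to use.

| setting | midnight | spring | teal | green | amber |
|---|---|---|---|---|---|
| starting material | 5.0 × 10⁻⁴ M | 5.0 × 10⁻⁴ M | 5.0 × 10⁻⁴ M | 5.0 × 10⁻⁴ M | 5.0 × 10⁻⁴ M |
| reagent | 0.32 mM | 0.71 mM | 0.475 mM | 0.475 mM | 0.475 mM |
| second substrate | 0.25 mM | 0.25 mM | 0.250 mM | 0.250 mM | 0.250 mM |
| third substrate | 0.25 mM | 0.25 mM | 0.250 mM | 0.250 mM | 0.250 mM |
| temperature | 5 °C | 38 °C | 50 °C | −10 °C | 20 °C |
| remark | run made earlier | run made earlier |  |  |  |
| time |  |  | 2.0 min | 2.0 min | 2.0 min |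

| midnight: time / min | midnight: target / % | spring: time / min | spring: target / % |
|---|---|---|---|
| 3.00 | 34.5 | 0.333 | 49.5 |
| 6.00 | 39.2 | 0.833 | 62.8 |
| 10.0 | 40.6 | 1.33 | 67.1 |
| 12.0 | 39.6 | 2.00 | 69.6 |
| 15.0 | 39.3 | 2.50 | 69.5 |
| 20.0 | 39.0 | 4.00 | 70.1 |

(readings scatter by 0.5 percentage points)

- candidate steps: starting material + reagent -> target; reagent + target -> over-reaction product; second substrate + reagent -> second product; third substrate + reagent -> third product

1. the flask with the highest amount of target, in percent of the starting material charged ("all alike" if they lie within 1.5 percentage points) (teal / green / amber / all alike)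
2. final target, as a percentage of the starting material charged, in teal
3. final target, as a percentage of the starting material charged, in green
4. final target, as a percentage of the starting material charged, in amber

In both runs the reagent is the limiting reagent: even the 0.71 mM of the spring run stands below the 1.00 mM of substrates together. Target therefore rises until the reagent is used, and then it stays flat.

While the substrates stay near their charges, the reagent decays pseudo-first-order, so the gap to the plateau shrinks exponentially. The first reading against the last then gives 1.39 min for the midnight run and 0.272 min for the spring run. This is rough for spring, where the reagent is large.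

I draw a straight line through the logarithms against temperature, which gives 2.92 min for green, 0.662 min for amber and 0.150 min for teal. Carry this reagent lifetime, the time in which the reagent falls by the factor e, and hold it against the time allowed.

The plateaus give the other half. The share of the reagent that reached target was 60.9 % in the midnight run, and it is lower in the warmer spring run, at 49.4 %. A straight line through the share itself against temperature, not through its logarithm, gives 66.2 % for green, 55.7 % for amber and 45.2 % for teal.

Target is then the share, times reagent per starting material, times the part of the reagent used. Teal finishes but wastes reagent, at 42.9 %. Green is cut off by the clock, at 31.2 %. Amber gets 50.3 %, so I would charge amber.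

The forecast, reckoned from relative rates, chooses amber too, with 43 % (39 % to 47 %) for teal, 29 % (23 % to 35 %) for green and 48.5 % (44 % to 53 %) for amber: “Warming therefore favours the side reactions.” Its green and amber figures lie a little below mine.

The flasks give 43.2 % in teal, 28.2 % in green and 49.1 % in amber, so amber stands highest, as the forecast said.

    starting material + reagent → target (k = 150 /M/s, Ea = 35.0 kJ/mol)
    reagent + target → over-reaction product (k = 5.70 /M/s, Ea = 57.0 kJ/mol)
    second substrate + reagent → second product (k = 120 /M/s, Ea = 53.0 kJ/mol)
    third substrate + reagent → third product (k = 270 /M/s, Ea = 47.0 kJ/mol)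
    (constants at 50 °C)

Green still holds 57 % of its reagent at 2.00 min, where its lifetime of 2.92 min gave 50.4 %, and amber holds 6.7 %, where 0.662 min gave 4.87 %. In the neighbour of amber charged with 8.5 × 10⁻⁴ M of starting material, scaling the starting-material step, whose reagent half-life in amber is 0.78 min at 0.343 min, shortens the lifetime to 0.468 min and gives 1.39 % of the reagent left, and that flask holds 1.58 % at 2.00 min.

Readings and results were generated by integration from invented constants, and the scatter is random.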